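## Retrosynthetic overview

1. Target 14 comes from angeloylation of the C6 hydroxyl of 13 (C–O), and 13 from a C6–OH-directed epoxidation of 12, which closes the final oxirane ring.
2. Key C–O bond: 12 arises by anti (SN2) opening of the cyclic vinyl oxirane 11 at allylic C1 with angelic acid. This proposed cobalt-catalysed step installs the first angelate with inversion and frees the C6–OH that steers the next step.
3. Vinyl oxirane 11 comes from enone 7 by α'-bromination, 1,2-reduction and ring closure.
4. The side chain of 7 comes from the isopropenyl group of (R)-carvone: allylic oxidation to enal 3, reagent-controlled allylboration (sets C8), acetylation, cross-metathesis with 2-methyl-2-butene.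
5. Ring order: the cyclohexene ring is taken intact from (R)-carvone 1; a transient C1–C6 oxirane is made and opened; the C2–C3 oxirane of the target is formed in the penultimate step.

Convention used below: ring atoms carry carvone numbering (C1 carbonyl carbon, C2 methyl-bearing carbon, C3, C4, C5 side-chain carbon, C6); the side chain is C7(=C14H2)–C8(O)–C9–C10=C11(CH3)2; α is the ring face to which the C5 side chain points, β the opposite face. In this convention the target is 8S, C1–OAng β, C6–OAng α, 2,3-oxirane α, C2–CH3 β (Ang = angeloyl, (Z)-2-methylbut-2-enoyl).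

## Route

Step 1
Reactants: 1 (R)-(−)-carvone
Product: 3 (R)-2-(4-methyl-5-oxocyclohex-3-en-1-yl)prop-2-enal, via 10-hydroxycarvone 2 (not isolated)
Conditions: SeO2 (0.3 equiv), t-BuOOH (3 equiv), CH2Cl2, 23 °C; then MnO2 (15 equiv), 23 °C
Reagents that add atoms: tert-butyl hydroperoxide CC(C)(C)OO (oxygen source); selenium dioxide O=[Se]=O (oxygen carrier)
Why: Catalytic SeO2 allylic oxidation (ene reaction, then [2,3]-sigmatropic shift) attacks the CH3 of the electron-rich 1,1-disubstituted alkene rather than the deactivated enone, the mild conditions avoid α-oxidation of the ketone, and MnO2 then oxidises only the primary allylic alcohol; no stereocentre is touched.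

Step 2
Reactants: 3 (R)-2-(4-methyl-5-oxocyclohex-3-en-1-yl)prop-2-enal
Product: 5 (R)-5-[(S)-3-hydroxyhexa-1,5-dien-2-yl]-2-methylcyclohex-2-en-1-one, via borinate ester 4 (not isolated)
Conditions: (−)-Ipc2B(allyl) (1.2 equiv, commercial solution, derived from (+)-α-pinene), Et2O, −78 °C; then HOCH2CH2NH2, 23 °C (no peroxide work-up, which would epoxidise the enone)
Reagents that add atoms: (−)-B-allyldiisopinocampheylborane C=CCB([C@@H]1C[C@@H]2C[C@H]([C@H]1C)C2(C)C)[C@@H]1C[C@@H]2C[C@H]([C@H]1C)C2(C)C
Why: Brown asymmetric allylboration through a closed chair transition state is reagent-controlled, adds to the Si face of the aldehyde to set C8 as S, and at −78 °C reacts with the aldehyde far faster than with the enone ketone.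

Step 3
Reactants: 5 (R)-5-[(S)-3-hydroxyhexa-1,5-dien-2-yl]-2-methylcyclohex-2-en-1-one
Product: 6 (S)-2-[(R)-4-methyl-5-oxocyclohex-3-en-1-yl]hexa-1,5-dien-3-yl acetate
Conditions: Ac2O, pyridine, DMAP (5 mol%), CH2Cl2, 0 → 23 °C
Reagents that add atoms: acetic anhydride CC(=O)OC(C)=O
Why: Nucleophile-catalysed acylation of the secondary alcohol proceeds with retention at C8 and masks the only hydroxyl that could later misdirect the vanadium epoxidation.

Step 4
Reactants: 6 (S)-2-[(R)-4-methyl-5-oxocyclohex-3-en-1-yl]hexa-1,5-dien-3-yl acetate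
Product: 7 (S)-6-methyl-2-[(R)-4-methyl-5-oxocyclohex-3-en-1-yl]hepta-1,5-dien-3-yl acetate
Conditions: 2-methyl-2-butene (30 equiv), second-generation Grubbs catalyst (H2IMes)(PCy3)Cl2Ru=CHPh (3 mol%), CH2Cl2, 40 °C, sealed tube
Reagents that add atoms: 2-methyl-2-butene CC=C(C)C
Why: Olefin cross-metathesis engages only the monosubstituted alkene (the hindered 1,1-disubstituted alkene and the enone are inert) and excess 2-methyl-2-butene converts it into the prenyl-type trisubstituted alkene.

Step 5
Reactants: 7 (S)-6-methyl-2-[(R)-4-methyl-5-oxocyclohex-3-en-1-yl]hepta-1,5-dien-3-yl acetate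
Product: 9 6β-bromo ketone (7 with bromine on C6, trans to the C5 side chain), via silyl dienol ether 8 (not isolated)
Conditions: TMSOTf (1.2 equiv), Et3N (1.5 equiv), CH2Cl2, 0 °C; then NBS (1.05 equiv), THF, −78 °C
Reagents that add atoms: N-bromosuccinimide O=C1CCC(=O)N1Br
Why: Soft enolisation gives the cross-conjugated 1-silyloxy-1(6),2-diene without touching the acetate, and electrophilic α-bromination of this silyl enol ether at C6 occurs anti to the adjacent C5 substituent, placing bromine β.

Step 6
Reactants: 9 6β-bromo ketone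
Product: 11 1α,6α-epoxy-2-ene (vinyl oxirane, oxirane cis to the C5 side chain), via trans-bromohydrin 10 (not isolated)
Conditions: NaBH4, CeCl3·7H2O, MeOH–THF, −78 → −40 °C; then solvent exchange, DBU (1.5 equiv), CH2Cl2, 0 → 23 °C; filtration through Et3N-deactivated silica
Reagents that add atoms: none
Why: Luche 1,2-reduction delivers hydride axially to the β-face (as in carvone itself) to give the 1α-alcohol trans to the 6β-bromide, and intramolecular Williamson displacement (SN2, inversion at C6) then closes the α-oxirane.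

Step 7
Reactants: 11 1α,6α-epoxy-2-ene (vinyl oxirane)
Product: 12 1β-angeloyloxy-6α-hydroxy-2-ene
Conditions: angelic acid (1.2 equiv), (salphen)Co(O2CC(CH3)=CHCH3) (5 mol%; trivalent cobalt; salphen = N,N'-bis(3,5-di-tert-butylsalicylidene)-1,2-phenylenediamine dianion), i-Pr2NEt (5 mol%), t-BuOMe, 0 → 23 °C
Reagents that add atoms: angelic acid C/C=C(/C)C(=O)O
Why: Proposed new method: cooperative carboxylate delivery by a trivalent cobalt salphen angelate to a cyclic 1,3-diene monoepoxide, in which one cobalt centre binds the oxirane oxygen as a Lewis acid and lengthens the allylic C1–O bond while a second cobalt–angelate hands its carboxylate to C1 from the β-face anti to the leaving oxygen (SN2, inversion, so C1–O is set β and the C6–OH is released α), the tight bimetallic transition state avoiding a free allyl cation (no SN2' product at C3, no attack at C6 next to the branched C5) and never activating the acyl group (no Z to E drift of the angelate); the closest known reaction type is the cobalt–salen-catalysed ring opening of meso and terminal epoxides by carboxylic acids, which has not been shown for vinyl oxiranes of cyclic dienes or with α,β-unsaturated acids.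

Step 8
Reactants: 12 1β-angeloyloxy-6α-hydroxy-2-ene
Product: 13 1β-angeloyloxy-2α,3α-epoxy-6α-ol
Conditions: VO(acac)2 (5 mol%), t-BuOOH (1.5 equiv, in decane), CH2Cl2, 0 → 23 °C
Reagents that add atoms: tert-butyl hydroperoxide CC(C)(C)OO
Why: In this hydroxyl-directed vanadium-catalysed epoxidation the vanadate ester of the axial homoallylic C6–OH delivers oxygen intramolecularly to the α-face of the trisubstituted C2=C3 alkene (syn to C6–OH, anti to the C1 angelate), setting C2 and C3, while the undirected prenyl alkene and the less nucleophilic C7=C14 alkene react much more slowly.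

Step 9
Reactants: 13 1β-angeloyloxy-2α,3α-epoxy-6α-ol
Product: 14 target, (8S)-8-acetoxy-1β,6α-bis(angeloyloxy)-2α,3α-epoxide
Conditions: angelic acid (4 equiv), 2,4,6-Cl3C6H2COCl (4 equiv), Et3N (4.4 equiv), toluene, 23 °C, filter; then 13, toluene, 80 °C
Reagents that add atoms: angelic acid C/C=C(/C)C(=O)O (delivered as its mixed anhydride with 2,4,6-trichlorobenzoic acid)
Why: Yamaguchi-type mixed-anhydride esterification run without a nucleophilic catalyst acylates the hindered C6–OH at the less hindered angeloyl carbonyl and avoids the addition–elimination pathway that isomerises angelates to tiglates; no stereocentre changes.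

## Compound list

1 | (R)-(−)-carvone, (R)-2-methyl-5-(prop-1-en-2-yl)cyclohex-2-en-1-one | C=C(C)[C@@H]1CC=C(C)C(=O)C1 | starting material
2 | (R)-10-hydroxycarvone, (R)-5-(3-hydroxyprop-1-en-2-yl)-2-methylcyclohex-2-en-1-one (not isolated) | C=C(CO)[C@@H]1CC=C(C)C(=O)C1 | intermediate
3 | (R)-2-(4-methyl-5-oxocyclohex-3-en-1-yl)prop-2-enal | C=C(C=O)[C@@H]1CC=C(C)C(=O)C1 | intermediate
4 | diisopinocampheylborinate ester of alcohol 5 (not isolated) | C=C([C@H](CC=C)OB([C@@H]2C[C@@H]3C[C@H]([C@H]2C)C3(C)C)[C@@H]2C[C@@H]3C[C@H]([C@H]2C)C3(C)C)[C@@H]1CC=C(C)C(=O)C1 | intermediate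
5 | (R)-5-[(S)-3-hydroxyhexa-1,5-dien-2-yl]-2-methylcyclohex-2-en-1-one | C=C([C@H](CC=C)O)[C@@H]1CC=C(C)C(=O)C1 | intermediate
6 | (S)-2-[(R)-4-methyl-5-oxocyclohex-3-en-1-yl]hexa-1,5-dien-3-yl acetate | C=C([C@H](CC=C)OC(C)=O)[C@@H]1CC=C(C)C(=O)C1 | intermediate
7 | (S)-6-methyl-2-[(R)-4-methyl-5-oxocyclohex-3-en-1-yl]hepta-1,5-dien-3-yl acetate | C=C([C@H](CC=C(C)C)OC(C)=O)[C@@H]1CC=C(C)C(=O)C1 | intermediate
8 | cross-conjugated trimethylsilyl dienol ether of 7 (C1–OSiMe3, C1=C6 and C2=C3; not isolated) | C=C([C@H](CC=C(C)C)OC(C)=O)[C@@H]1CC=C(C)C(O[Si](C)(C)C)=C1 | intermediate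
9 | 6β-bromo ketone: 7 with Br on C6, trans to the C5 side chain | C=C([C@H](CC=C(C)C)OC(C)=O)[C@@H]1CC=C(C)C(=O)[C@H]1Br | intermediate
10 | trans-bromohydrin: 1α-hydroxy-6β-bromo-2-ene, OH cis to the side chain (not isolated) | C=C([C@H](CC=C(C)C)OC(C)=O)[C@@H]1CC=C(C)[C@H](O)[C@H]1Br | intermediate
11 | vinyl oxirane: 1α,6α-epoxy-2-ene, oxirane cis to the side chain | C=C([C@H](CC=C(C)C)OC(C)=O)[C@@H]1CC=C(C)[C@@H]2O[C@H]12 | intermediate
12 | 1β-angeloyloxy-6α-hydroxy-2-ene (trans hydroxy ester, OH cis to the side chain) | C=C([C@H](CC=C(C)C)OC(C)=O)[C@@H]1CC=C(C)[C@@H](OC(=O)/C(C)=C\C)[C@@H]1O | intermediate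
13 | 1β-angeloyloxy-2α,3α-epoxy-6α-ol (oxirane cis to C6–OH and to the side chain) | C=C([C@H](CC=C(C)C)OC(C)=O)[C@@H]1C[C@@H]2O[C@]2(C)[C@@H](OC(=O)/C(C)=C\C)[C@@H]1O | intermediate
14 | CNP0188566.1: (8S)-8-acetoxy-1β,6α-bis(angeloyloxy)-2α,3α-epoxybisabola-7(14),10-diene in the numbering used here | C=C([C@H](CC=C(C)C)OC(C)=O)[C@@H]1C[C@@H]2O[C@]2(C)[C@@H](OC(=O)/C(C)=C\C)[C@@H]1OC(=O)/C(C)=C\C | target

## Step count and risks

Total steps: 9. Longest linear sequence: 9 (fully linear from 1).

The three steps most likely to fail: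

Step 1 (allylic oxidation of carvone). The risk is a modest yield and over-oxidation. The fallback sets out from 1: ene-type allylic chlorination with Ca(OCl)2 and CO2 in CH2Cl2–H2O at 0 °C gives (R)-10-chlorocarvone F1. Its primary allylic chloride is then oxidised with N-methylmorpholine N-oxide and catalytic NaI in MeCN at 23 °C (amine-oxide oxidation of an activated halide), and the route is rejoined at 3.

Step 5 (α'-bromination). The bromo ketone can epimerise at C6, lose HBr towards a phenol, or form alongside bromination of the prenyl alkene. The fallback sets out from 7 and installs an oxygen leaving group instead. LiN(SiMe3)2 in THF at −78 °C followed by 2-(phenylsulfonyl)-3-phenyloxaziridine hydroxylates the enolate anti to the C5 substituent to give the 6β-hydroxy enone F2. MsCl and Et3N give the 6β-mesylate F3. NaBH4 with CeCl3·7H2O gives the 1α-hydroxy-6β-mesylate F4. KOt-Bu in THF at −20 °C closes the oxirane, and the route is rejoined at 11.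

Step 7 (the proposed cobalt-catalysed opening). The risks are attack at C6 or at C3 (SN2'), Lewis-acid rearrangement of the vinyl oxirane, and acyl migration in 12. The fallback uses known chemistry only and sets out from 9. SN2 displacement of the α-keto bromide with cesium angelate, CsO2CC(CH3)=CHCH3 (from Cs2CO3 and angelic acid), in DMF at 0 °C inverts C6 and gives the 6α-angeloyloxy enone F5. Luche reduction (NaBH4, CeCl3·7H2O), with hydride anti to the axial ester, gives the 1α-alcohol F6. VO(acac)2 with t-BuOOH, directed by the allylic hydroxyl, gives the 2α,3α-epoxy-1α-ol F7. Mitsunobu esterification with angelic acid (PPh3, diisopropyl azodicarboxylate, toluene, 0 → 23 °C) inverts C1, and the route is rejoined at 14.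

## Further compounds

F1 | step 1 | (R)-10-chlorocarvone, (R)-5-(3-chloroprop-1-en-2-yl)-2-methylcyclohex-2-en-1-one | C=C(CCl)[C@@H]1CC=C(C)C(=O)C1
F2 | step 5 | 6β-hydroxy enone: 7 with OH on C6, trans to the C5 side chain | C=C([C@H](CC=C(C)C)OC(C)=O)[C@@H]1CC=C(C)C(=O)[C@H]1O
F3 | step 5 | 6β-mesyloxy enone: methanesulfonate of F2 | C=C([C@H](CC=C(C)C)OC(C)=O)[C@@H]1CC=C(C)C(=O)[C@H]1OS(C)(=O)=O
F4 | step 5 | 1α-hydroxy-6β-mesyloxy-2-ene (trans, OH cis to the side chain) | C=C([C@H](CC=C(C)C)OC(C)=O)[C@@H]1CC=C(C)[C@H](O)[C@H]1OS(C)(=O)=O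
F5 | step 7 | 6α-angeloyloxy enone: 7 with OAng on C6, cis to the C5 side chain | C=C([C@H](CC=C(C)C)OC(C)=O)[C@@H]1CC=C(C)C(=O)[C@@H]1OC(=O)/C(C)=C\C
F6 | step 7 | 6α-angeloyloxy-1α-hydroxy-2-ene (cis hydroxy ester) | C=C([C@H](CC=C(C)C)OC(C)=O)[C@@H]1CC=C(C)[C@H](O)[C@@H]1OC(=O)/C(C)=C\C
F7 | step 7 | 6α-angeloyloxy-2α,3α-epoxy-1α-ol | C=C([C@H](CC=C(C)C)OC(C)=O)[C@@H]1C[C@@H]2O[C@]2(C)[C@H](O)[C@@H]1OC(=O)/C(C)=C\C
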